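**Retrosynthetic overview**
1. The dihydropyran ring is cut by a retro-hetero-Diels–Alder reaction into (−)-β-caryophyllene (its C4=C5 alkene) and the o-quinone methide made from benzaldehyde and 2,4-diformylphloroglucinol.
2. (−)-β-Caryophyllene comes from achiral farnesyl diphosphate through a terpene cyclase, which builds the nine-membered ring and then the cyclobutane and sets C1 and C9.
3. Farnesyl diphosphate comes from (2E,6E)-farnesol (chloride, then diphosphate displacement); the dialdehyde comes from phloroglucinol (Vilsmeier–Haack).
4. Ring order: nine-membered ring, cyclobutane (both in the enzymatic step), then the dihydropyran (last step); the arene is bought.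

Assumption: farnesol is used as the pure, achiral (2E,6E) isomer, and the cyclase is a recombinant plant (−)-β-caryophyllene synthase (EC 4.2.3.57, for example QHS1 of Artemisia annua, expressed in E. coli). Caryophyllane numbering is used for the terpenoid part (C1′ = benzylic carbon); in it the target is (1R,4R,5S,9S,1′R), a guajadial-type adduct.

**Step 1**
Reactants: 1 (2E,6E)-farnesol
Product: 3 (2E,6E)-farnesyl chloride, via farnesyloxydimethylsulfonium chloride 2 (not isolated)
Conditions: NCS, Me2S, CH2Cl2, −40 → 0 °C, 2 h; pentane extraction, used crude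
Reagents that add atoms: N-chlorosuccinimide (O=C1CCC(=O)N1Cl)
Why: Corey–Kim-type chlorination, in which the alcohol is activated as alkoxysulfonium 2 and chloride displaces DMSO at the primary allylic carbon under cold, neutral conditions, so there is no allylic transposition or E/Z isomerisation and no stereocentre is involved.

**Step 2**
Reactants: 3 (2E,6E)-farnesyl chloride
Product: 5 trisammonium (2E,6E)-farnesyl diphosphate, via bis(tetrabutylammonium) farnesyl hydrogen diphosphate 4 (not isolated)
Conditions: (n-Bu4N)3HP2O7 (2 equiv), dry MeCN, rt, 2 h; Dowex 50W-X8 (NH4+ form), 25 mM NH4HCO3/2% i-PrOH; cellulose chromatography (i-PrOH/MeCN/0.1 M NH4HCO3); lyophilise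
Reagents that add atoms: tris(tetrabutylammonium) hydrogen diphosphate (CCCC[N+](CCCC)(CCCC)CCCC.CCCC[N+](CCCC)(CCCC)CCCC.CCCC[N+](CCCC)(CCCC)CCCC.OP(=O)([O-])OP(=O)([O-])[O-]); ammonium hydrogencarbonate ([NH4+].OC(=O)[O-])
Why: SN2 displacement (Davisson–Poulter diphosphorylation) of the primary allylic chloride by the soluble hydrogen diphosphate trianion, followed by cation exchange to the water-soluble ammonium salt that terpene synthases accept; no stereocentre is involved.

**Step 3**
Reactants: 5 trisammonium (2E,6E)-farnesyl diphosphate
Product: 6 (−)-(E)-β-caryophyllene (1R,9S)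
Conditions: recombinant (−)-β-caryophyllene synthase (a terpene cyclase, sesquiterpene synthase of the ionisation-dependent class one), MgCl2 (10 mM), HEPES pH 7.5, DTT, 10% glycerol, pentane overlay, 30 °C, 24 h, 5 fed in portions; pentane extraction, 10% AgNO3 on SiO2 to remove α-humulene
Reagents that add atoms: none
Why: Enzymatic cationic cyclisation by a terpene cyclase, in which magnesium-assisted ionisation of the diphosphate in the chiral active site is followed by C1–C11 closure (farnesyl numbering) to the humulyl cation, C2–C10 closure to the cyclobutane and loss of a proton from the methyl on C3, so the enzyme acts as the asymmetric catalyst on achiral 5 and creates the first two stereocentres (caryophyllane C1 R and C9 S, trans ring fusion) together with the E ring alkene.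

**Step 4**
Reactants: 7 phloroglucinol
Product: 10 2,4,6-trihydroxybenzene-1,3-dicarbaldehyde, via mono(dimethyliminium) chloride 8 (not isolated), via bis(dimethyliminium) dichloride 9 (not isolated)
Conditions: POCl3 (2.2 equiv), DMF (2.2 equiv), 1,4-dioxane, 0 °C → rt, 12 h; then H2O, rt; filter, recrystallise
Reagents that add atoms: N,N-dimethylformamide (CN(C)C=O); water (O)
Why: Vilsmeier–Haack formylation, in which the chloroiminium electrophile attacks the very electron-rich ring twice (each iminium group deactivates the ring, so 2.2 equivalents stop largely at the bis-adduct) and water hydrolyses 9 to the hydrogen-bond-stabilised dialdehyde; no stereocentre is involved.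

**Step 5**
Reactants: 6 (−)-(E)-β-caryophyllene; 10 2,4,6-trihydroxybenzene-1,3-dicarbaldehyde; 11 benzaldehyde
Product: 14 target (1R,4R,5S,9S,1′R)-meroterpenoid, via benzylic carbinol 12 (not isolated), via o-quinone methide 13 (not isolated)
Conditions: 10 (1 equiv), 11 (2 equiv), 6 (2 equiv), TsOH·H2O (5% w/v) in H2O, 100 °C, 16 h; SiO2, then preparative C18 HPLC
Reagents that add atoms: none
Why: Acid-promoted Knoevenagel-type condensation of 10 with 11 gives o-quinone methide 13, which the strained trans C4=C5 alkene of 6 traps in an inverse-electron-demand hetero-Diels–Alder reaction (oxygen to the more substituted C4, the exocyclic alkene being far less reactive); suprafacial addition turns the E geometry into the trans C4-methyl/C5-H ring fusion, attack on the exposed face of the predominant βα conformer gives 4R,5S, and the transition state with phenyl outside and C5–H under the heterodiene gives 1′R, the minor diastereomers being removed by HPLC.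

**Compound list**
1 | (2E,6E)-farnesol | CC(C)=CCC/C(C)=C/CC/C(C)=C/CO | starting material
2 | farnesyloxydimethylsulfonium chloride (2E,6E) | CC(C)=CCC/C(C)=C/CC/C(C)=C/CO[S+](C)C.[Cl-] | intermediate (not isolated)
3 | (2E,6E)-farnesyl chloride | CC(C)=CCC/C(C)=C/CC/C(C)=C/CCl | intermediate
4 | bis(tetrabutylammonium) (2E,6E)-farnesyl hydrogen diphosphate | CC(C)=CCC/C(C)=C/CC/C(C)=C/COP(=O)([O-])OP(=O)(O)[O-].CCCC[N+](CCCC)(CCCC)CCCC.CCCC[N+](CCCC)(CCCC)CCCC | intermediate (not isolated)
5 | trisammonium (2E,6E)-farnesyl diphosphate | CC(C)=CCC/C(C)=C/CC/C(C)=C/COP(=O)([O-])OP(=O)([O-])[O-].[NH4+].[NH4+].[NH4+] | intermediate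
6 | (−)-(E)-β-caryophyllene, (1R,4E,9S)-4,11,11-trimethyl-8-methylenebicyclo[7.2.0]undec-4-ene | C/C1=C\CCC(=C)[C@H]2CC(C)(C)[C@@H]2CC1 | intermediate
7 | phloroglucinol (benzene-1,3,5-triol) | Oc1cc(O)cc(O)c1 | starting material
8 | N,N-dimethyl(2,4,6-trihydroxybenzylidene)iminium chloride | C[N+](C)=Cc1c(O)cc(O)cc1O.[Cl-] | intermediate (not isolated)
9 | 2,4-bis[(dimethyliminio)methyl]benzene-1,3,5-triol dichloride | C[N+](C)=Cc1c(O)cc(O)c(C=[N+](C)C)c1O.[Cl-].[Cl-] | intermediate (not isolated)
10 | 2,4,6-trihydroxybenzene-1,3-dicarbaldehyde (2,4-diformylphloroglucinol) | O=Cc1c(O)cc(O)c(C=O)c1O | intermediate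
11 | benzaldehyde | O=Cc1ccccc1 | starting material
12 | 2,4,6-trihydroxy-5-[hydroxy(phenyl)methyl]benzene-1,3-dicarbaldehyde (racemic carbinol) | O=Cc1c(O)c(C=O)c(O)c(C(O)c2ccccc2)c1O | intermediate (not isolated)
13 | 6-benzylidene-3,5-diformyl-2,4-dihydroxycyclohexa-2,4-dien-1-one (o-quinone methide; benzylidene geometry not fixed, the two forms interconvert by tautomerism) | O=CC1=C(O)C(C=O)=C(O)C(=Cc2ccccc2)C1=O | intermediate (not isolated)
14 | target: (1R,4R,5S,9S,1′R) adduct; 6,8-diformyl-5,7-dihydroxy-2-methyl-4-phenylchroman trans-fused through chroman C2/C3 (= caryophyllane C4/C5) to the caryophyllane bicycle, which keeps the exocyclic methylene, the gem-dimethylcyclobutane and the 1R,9S trans fusion; H-1′ anti to H-5 and syn to the C4 methyl | C=C1CC[C@H]2[C@H](c3ccccc3)c3c(O)c(C=O)c(O)c(C=O)c3O[C@]2(C)CC[C@@H]2[C@@H]1CC2(C)C | target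

**Step count**
Total steps: 5. Longest linear sequence: 4 steps (steps 1, 2, 3, 5); step 4 is a one-step branch.

**Steps most likely to fail**

Step 5. A modest yield (about a quarter of the material) is expected: the o-quinone methide also reacts with the less populated ββ conformer and through the other endo/exo arrangement, and hot aqueous acid can rearrange 6. The fallback sets out from 10 and 11 and comes back at 13, from which 14 follows as before. Compounds 10, 11 and morpholine (EtOH, 40 °C) give, by a Betti-type Mannich condensation, the isolable Mannich base 2,4,6-trihydroxy-5-[morpholin-4-yl(phenyl)methyl]benzene-1,3-dicarbaldehyde F1. F1 is then heated with 6 (3 equiv) in toluene at 100 °C with AcOH (1.1 equiv). Retro-Mannich loss of morpholine regenerates 13 without water or strong acid, and 6 traps it in the same hetero-Diels–Alder reaction.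

Step 3. Terpene cyclases turn over slowly, diphosphate and its magnesium salt inhibit them, stray phosphatases hydrolyse 5, and some α-humulene is co-formed. The fallback sets out from 1 and comes back at 6, as a one-pot cascade (Tris pH 8, MgCl2, KCl, 30 °C, pentane overlay). A promiscuous prenol kinase of the undecaprenol kinase type converts 1 into (2E,6E)-farnesyl dihydrogen phosphate F2. An archaeal isopentenyl phosphate kinase converts F2 into (2E,6E)-farnesyl diphosphate F3 (the anion of 5 without its ammonium counter-ions), with catalytic ATP recycled by pyruvate kinase and phosphoenolpyruvate. The same cyclase converts F3 into 6 as it forms. The substrate never accumulates, so hydrolysis and inhibition are suppressed, and steps 1 and 2 are bypassed.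

Step 2. The diphosphate reagent is hygroscopic, the allylic chloride can hydrolyse or eliminate, and material is lost in ion exchange and cellulose chromatography. The fallback sets out from 1 and comes back at 5. Direct phosphorylation of 1 with Cl3CCN and bis(triethylammonium) hydrogen phosphate in MeCN at 37 °C first gives bis(triethylammonium) (2E,6E)-farnesyl phosphate F4, which is phosphorylated again in the same pot. The diphosphate is separated from F4 and the triphosphate on SiO2 (i-PrOH/conc. NH4OH/H2O) and obtained as the ammonium salt 5.

**Further compounds**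
F1 | step 5 | 2,4,6-trihydroxy-5-[morpholin-4-yl(phenyl)methyl]benzene-1,3-dicarbaldehyde (racemic) | O=Cc1c(O)c(C=O)c(O)c(C(N2CCOCC2)c2ccccc2)c1O
F2 | step 3 | (2E,6E)-farnesyl dihydrogen phosphate | CC(C)=CCC/C(C)=C/CC/C(C)=C/COP(=O)(O)O
F3 | step 3 | (2E,6E)-farnesyl diphosphate, acid form of 5 | CC(C)=CCC/C(C)=C/CC/C(C)=C/COP(=O)(O)OP(=O)(O)O
F4 | step 2 | bis(triethylammonium) (2E,6E)-farnesyl phosphate | CC(C)=CCC/C(C)=C/CC/C(C)=C/COP(=O)([O-])[O-].CC[NH+](CC)CC.CC[NH+](CC)CC
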